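**Plan**
- Retrosynthesis: the C4 carboxyl is stepped back to a formyl group and the decalin acid is masked as its allyl ester. The cyclohexene is then cut at its two bonds to the ring-fusion carbons (C4–C12' and C5–C15', primes = labdane numbers), a retro-[4+2] that gives a C15 enal and a C20 diene.
- Enabling feature: the cyclohexene has its C=C(CH3) bond opposite the fusion bond, a carboxyl on the quaternary fusion carbon C4, and a trans fusion to the nine-membered ring. This is the imprint of the 12E,14-diene of trans-communic acid on a strained, carbonyl-conjugated ring-trans C4=C5 olefin of the bicyclo[7.2.0]undecene.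
- Forward order: the cyclobutane/nine-membered bicycle comes from (−)-β-caryophyllene and the decalin from trans-communic acid. The cyclohexene is closed last and joins the two halves, then CHO → CO2H and deallylation.
- Dienophile: SeO2 oxidation of C14 (which turns C4=C5 ring-cis), directed epoxidation, phosphorus-betaine inversion back to ring-trans, MnO2.
- Stereochemistry: C1, C9 and the four decalin centres come from the chiral pool. C4 and C5 come from the ring-trans geometry and the exposed olefin face. The CH next to C4 comes from the endo mode and the E-diene.

Key step: step 6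

Assumption: trans-communic acid and (−)-β-caryophyllene are taken as purchasable natural products. Caryophyllane numbers (C14 = carbon on C4, C15 = methylidene carbon on C8) and labdane numbers are used, and "ring-trans"/"ring-cis" describe C4=C5 by the ring carbons C3 and C6, because the CIP letter changes with the oxidation level of C14.

Step 1
Reactants: 1 (−)-β-caryophyllene
Product: 2 14-hydroxyisocaryophyllene (ring-cis allylic alcohol)
Conditions: SeO2 (0.5 equiv), t-BuOOH (2 equiv), CH2Cl2, 0 °C → rt
Reagents that add atoms: tert-butyl hydroperoxide CC(C)(C)OO; selenium dioxide O=[Se]=O (oxygen carrier, reoxidised by the hydroperoxide)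
Why: Riley allylic oxidation, in which ene attack of SeO2 on the strained trisubstituted C4=C5 bond (Se to C5, hydrogen from the C14 methyl) and a [2,3]-sigmatropic shift put oxygen on C14 and rebuild C4=C5 with the new CH2OH trans to C6, the usual E-selective course, which in this ring turns the olefin from ring-trans to ring-cis as is known for methyl groups on ring-trans olefins of ten-membered germacrane rings; no stereocentre is formed.

Step 2
Reactants: 2 14-hydroxyisocaryophyllene
Product: 3 cis-4,5-epoxide of 2
Conditions: VO(acac)2 (2 mol%), t-BuOOH (1.5 equiv), CH2Cl2, 0 °C → rt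
Reagents that add atoms: tert-butyl hydroperoxide CC(C)(C)OO
Why: Hydroxyl-directed epoxidation through a vanadium alkoxide–alkylperoxide complex is selective for the allylic-alcohol olefin over the exocyclic methylene and adds oxygen syn, so the ring-cis olefin should give a cis-epoxide, and the face attacked (drawn for one face) does not matter because C4 and C5 become sp2 again in step 3.

Step 3
Reactants: 3 cis-4,5-epoxide of 2
Product: 6 14-hydroxy-β-caryophyllene (ring-trans allylic alcohol), via dilithium phosphino-alkoxide 4 (not isolated), via phosphonium betaine 5 (not isolated)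
Conditions: n-BuLi (1.0 equiv), THF, −78 °C; LiPPh2 (1.3 equiv), 0 °C → rt; MeI (3 equiv), rt; H2O work-up
Reagents that add atoms: none
Why: Phosphorus-betaine olefin inversion, in which, after deprotonation of the hydroxyl, Ph2P− opens the epoxide by SN2 at the secondary C5 with inversion, P-methylation gives the betaine, and syn-elimination of Ph2P(O)Me through an oxaphosphetane converts the cis-epoxide into the ring-trans olefin, a sequence known to deliver even trans-cyclooctene from cis-cyclooctene oxide.

Step 4
Reactants: 6 14-hydroxy-β-caryophyllene
Product: 7 β-caryophyllen-14-al (ring-trans enal)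
Conditions: activated MnO2 (15 equiv), CH2Cl2, rt
Reagents that add atoms: none
Why: Oxidation of the primary allylic alcohol on activated MnO2 is neutral and selective for allylic alcohols, so the strained ring-trans olefin and the exocyclic methylene should be kept and the enal not over-oxidised.

Step 5
Reactants: 8 trans-communic acid
Product: 9 allyl trans-communate
Conditions: allyl bromide (1.5 equiv), K2CO3 (2 equiv), DMF, rt, argon, dark
Reagents that add atoms: allyl bromide C=CCBr
Why: SN2 O-alkylation of the potassium carboxylate does not depend on attack at the hindered axial C19 carbonyl and gives an ester that shields the acid from the aluminium reagent of step 6 and is later removed without hydrolysis.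

Step 6
Reactants: 7 β-caryophyllen-14-al (dienophile, 1.5 equiv); 9 allyl trans-communate (diene)
Product: 10 [4+2] adduct aldehyde (allyl ester)
Conditions: Me2AlCl (2.5 equiv), CH2Cl2, −78 → −30 °C; then H2O
Reagents that add atoms: none
Why: Me2AlCl binds the formyl oxygen of 7 and lowers the LUMO of the C4=C5 olefin, which is already strained by the ring-trans nine-membered ring, so that a concerted but asynchronous normal-demand [4+2] cycloaddition with the s-cis 12E,14-diene of 9 should proceed at low temperature; the closest known reaction type is the alkylaluminium-chloride-promoted Diels–Alder reaction of α,β-disubstituted enals with 1,2-disubstituted dienes of the 1-vinylcycloalkene kind, and [4+2] additions to the ring-trans olefin of caryophyllene itself are known. The cyclohexene closes by intermolecular [4+2] cycloaddition, suprafacial on both partners, with the C15'–C5 bond leading and the C12'–C4 bond following. The quaternary C4 and the neighbouring C5 are set together: their trans relation is the ring-trans olefin geometry carried over by suprafacial addition, and their absolute sense follows from attack on the outer face of that olefin in the dominant ring conformers, the face that peracids also use, the inner face being covered by the ring. The third centre, the former diene carbon C12', is set by the endo position of the aluminium-bound formyl group together with the E geometry of C12'=C13', which places the CH2–decalin arm cis to the formyl group. The step needs ortho regioselectivity, endo selectivity, one olefin face and reaction at the diene only: the β-carbon C5 with the largest LUMO coefficient bonds first to the unhindered CH2 terminus C15', the Lewis acid strengthens the endo preference, and the isolated exocyclic methylenes of both partners are neither dienes nor activated.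

Step 7
Reactants: 10 [4+2] adduct aldehyde (allyl ester)
Product: 11 adduct carboxylic acid (allyl ester)
Conditions: NaClO2 (5 equiv), NaH2PO4 (5 equiv), 2-methyl-2-butene (30 equiv), t-BuOH/THF/H2O, 0 °C → rt
Reagents that add atoms: sodium chlorite [Na+].[O-]Cl=O
Why: Pinnick oxidation (chlorous acid adds to the formyl group and fragments to the acid and HOCl) works on neopentyl aldehydes without α-hydrogen, cannot epimerise the quaternary centre, and the excess 2-methyl-2-butene intercepts HOCl before it reaches the four C=C bonds.

Step 8
Reactants: 11 adduct carboxylic acid (allyl ester)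
Product: 12 target diacid CNP0330729.1
Conditions: Pd(PPh3)4 (5 mol%), morpholine (10 equiv), THF, rt; then dilute aq. citric acid
Reagents that add atoms: none
Why: Tsuji–Trost deallylation, in which zerovalent palladium ionises the allyl ester to a π-allyl complex and the carboxylate and morpholine takes up the allyl group, touches neither the hindered carbonyl nor any olefin or stereocentre, so acidic work-up should give the diacid.

**Compound list**
1 | (−)-β-caryophyllene; (1R,4E,9S)-4,11,11-trimethyl-8-methylidenebicyclo[7.2.0]undec-4-ene (C4=C5 ring-trans) | C=C1CC/C=C(\C)CC[C@@H]2[C@@H]1CC2(C)C | starting material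
2 | 14-hydroxyisocaryophyllene; [(1R,4E,9S)-11,11-dimethyl-8-methylidenebicyclo[7.2.0]undec-4-en-4-yl]methanol (C4=C5 ring-cis, C3 and C6 on the same side) | C=C1CC/C=C(/CO)CC[C@@H]2[C@@H]1CC2(C)C | intermediate
3 | cis-4,5-epoxide of 2; (1R,4R,5R,9S)-4,5-epoxyisocaryophyll-8(15)-en-14-ol (C3 and C6 cis on the oxirane) | C=C1CC[C@H]2O[C@@]2(CO)CC[C@@H]2[C@@H]1CC2(C)C | intermediate
4 | dilithium alkoxide of the 5-(diphenylphosphanyl)-4,14-diol (P on C5 with inverted configuration, anti to the oxygen on C4) | C=C1CC[C@H](P(c2ccccc2)c2ccccc2)[C@]([O-])(C[O-])CC[C@@H]2[C@@H]1CC2(C)C.[Li+].[Li+] | intermediate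
5 | P-methyl-diphenylphosphonium betaine of 4 (C4–O−, C5–P+, lithium 14-alkoxide) | C=C1CC[C@H]([P+](C)(c2ccccc2)c2ccccc2)[C@]([O-])(C[O-])CC[C@@H]2[C@@H]1CC2(C)C.[Li+] | intermediate
6 | 14-hydroxy-β-caryophyllene; [(1R,4Z,9S)-11,11-dimethyl-8-methylidenebicyclo[7.2.0]undec-4-en-4-yl]methanol (C4=C5 ring-trans) | C=C1CC/C=C(\CO)CC[C@@H]2[C@@H]1CC2(C)C | intermediate
7 | β-caryophyllen-14-al; (1R,4Z,9S)-11,11-dimethyl-8-methylidenebicyclo[7.2.0]undec-4-ene-4-carbaldehyde (ring-trans, CHO cis to C6) | C=C1CC/C=C(\C=O)CC[C@@H]2[C@@H]1CC2(C)C | intermediate
8 | trans-communic acid; (1S,4aR,5S,8aR)-1,4a-dimethyl-6-methylidene-5-[(2E)-3-methylpenta-2,4-dien-1-yl]decahydronaphthalene-1-carboxylic acid | C=C/C(C)=C/C[C@H]1C(=C)CC[C@@H]2[C@]1(C)CCC[C@]2(C)C(=O)O | starting material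
9 | allyl trans-communate (prop-2-enyl ester of 8) | C=C/C(C)=C/C[C@H]1C(=C)CC[C@@H]2[C@]1(C)CCC[C@]2(C)C(=O)OCC=C | intermediate
10 | [4+2] adduct aldehyde: cyclohexene fused trans to the nine-membered ring at caryophyllane C4–C5, CHO on C4, H on C5 trans to CHO, ring C=C(CH3) next to the CH that carries the CH2–decalin arm cis to CHO; allyl ester on the decalin | C=C1CC[C@H]2CC=C(C)[C@@H](C[C@H]3C(=C)CC[C@@H]4[C@]3(C)CCC[C@]4(C)C(=O)OCC=C)[C@]2(C=O)CC[C@@H]2[C@@H]1CC2(C)C | intermediate
11 | adduct carboxylic acid (CO2H on C4 in place of CHO, same configuration; allyl ester on the decalin) | C=C1CC[C@H]2CC=C(C)[C@@H](C[C@H]3C(=C)CC[C@@H]4[C@]3(C)CCC[C@]4(C)C(=O)OCC=C)[C@]2(C(=O)O)CC[C@@H]2[C@@H]1CC2(C)C | intermediate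
12 | target diacid CNP0330729.1 (both carboxyl groups free) | C=C1CC[C@H]2CC=C(C)[C@@H](C[C@H]3C(=C)CC[C@@H]4[C@]3(C)CCC[C@]4(C)C(=O)O)[C@]2(C(=O)O)CC[C@@H]2[C@@H]1CC2(C)C | target

Total steps: 8. Longest linear sequence: 7 steps (steps 1, 2, 3, 4, 6, 7, 8).

**Steps most likely to fail**

Step 6. The aluminium-bound enal may be attacked across the ring by its own exocyclic C8=C15 bond, the ring-trans enal may isomerise, the diene may oligomerise under the Lewis acid, and the minor ring conformer of 7 may add through its other olefin face. The fallback uses no Lewis acid, no protecting group and another oxidation level. Starting from 7, Pinnick oxidation (NaClO2, NaH2PO4, 2-methyl-2-butene) should give ring-trans β-caryophyllen-14-oic acid F1. F1 would then be heated with free trans-communic acid 8 in toluene at 10–12 kbar and 40–60 °C. This thermal [4+2] cycloaddition of the two acids, endo with respect to the carboxyl group, should give 12 directly. The fallback returns to the route at 12, and steps 5, 7 and 8 fall away.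

Step 1. Ene attack may compete at the other allylic positions (C3, C7, C9), the alcohol may be over-oxidised, the peroxide may epoxidise the strained olefin, or the olefin geometry may turn only in part. The fallback keeps the geometry by retention through a vicinal diol instead of inversion, and sets out from 1.
- mCPBA/NaHCO3 in CH2Cl2 should give (−)-caryophyllene oxide F2 by outer-face epoxidation.
- Et2Al–TMP in toluene at 0 °C should isomerise F2 to the exocyclic allylic alcohol caryophylla-4(14),8(15)-dien-5-ol F3.
- VO(acac)2/t-BuOOH should give 4,14-epoxycaryophyll-8(15)-en-5-ol F4, the new C4–O bond being expected on the side of the former epoxide oxygen through allylic 1,2-strain control.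
- Ti(OiPr)4/PhCO2H should open F4 at C14 to the 14-benzoyloxy-4,5-diol F5.
- Thiocarbonyldiimidazole in hot toluene should give the cyclic 4,5-thiocarbonate F6.
- Corey–Winter olefination with 1,3-dimethyl-2-phenyl-1,3,2-diazaphospholidine at 40 °C should give 14-benzoyloxy-β-caryophyllene F7 by stereospecific syn-elimination to the ring-trans olefin.
- K2CO3/MeOH then gives 6, where the fallback rejoins the route; steps 2 and 3 fall away.

Step 3. SN2 opening of the hindered medium-ring epoxide may be slow, the neighbouring lithium alkoxide may shift the epoxide toward C14 (Payne rearrangement) with attack then at C14, or the betaine may fail to reach the syn-periplanar geometry. The fallback replaces chemical inversion by photochemical inversion. Starting from 2, MnO2 in CH2Cl2 should give the ring-cis enal isocaryophyllen-14-al F8. Irradiation of F8 (about 350 nm, pentane, flow loop through AgNO3-impregnated silica that retains the more strained ring-trans isomer, release with aqueous NH3) should drive the cis-to-trans isomerisation known for medium-ring cycloalkenes and enones. This gives 7, where the fallback rejoins the route; step 4 falls away as well.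

Further compounds
F1 | step 6 | β-caryophyllen-14-oic acid; (1R,4Z,9S)-11,11-dimethyl-8-methylidenebicyclo[7.2.0]undec-4-ene-4-carboxylic acid (ring-trans) | C=C1CC/C=C(\C(=O)O)CC[C@@H]2[C@@H]1CC2(C)C
F2 | step 1 | (−)-caryophyllene oxide; (1R,4R,5R,9S)-4,5-epoxycaryophyll-8(15)-ene | C=C1CC[C@H]2O[C@]2(C)CC[C@@H]2[C@@H]1CC2(C)C
F3 | step 1 | (1R,5R,9S)-caryophylla-4(14),8(15)-dien-5-ol | C=C1CC[C@@H](O)C(=C)CC[C@@H]2[C@@H]1CC2(C)C
F4 | step 1 | (1R,4S,5R,9S)-4,14-epoxycaryophyll-8(15)-en-5-ol (C4–O on the side of the former epoxide oxygen) | C=C1CC[C@@H](O)[C@@]2(CO2)CC[C@@H]3[C@@H]1CC3(C)C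
F5 | step 1 | 14-benzoyloxycaryophyll-8(15)-ene-4,5-diol (configuration at C4 and C5 as in F4) | C=C1CC[C@@H](O)[C@@](O)(COC(=O)c2ccccc2)CC[C@@H]2[C@@H]1CC2(C)C
F6 | step 1 | cyclic 4,5-thiocarbonate of F5 | C=C1CC[C@H]2OC(=S)O[C@]2(COC(=O)c3ccccc3)CC[C@@H]4[C@@H]1CC4(C)C
F7 | step 1 | 14-benzoyloxy-β-caryophyllene (ring-trans) | C=C1CC/C=C(\COC(=O)c2ccccc2)CC[C@@H]2[C@@H]1CC2(C)C
F8 | step 3 | isocaryophyllen-14-al; (1R,4E,9S)-11,11-dimethyl-8-methylidenebicyclo[7.2.0]undec-4-ene-4-carbaldehyde (ring-cis) | C=C1CC/C=C(/C=O)CC[C@@H]2[C@@H]1CC2(C)C
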